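**Strategy.** The route rests on disconnecting ring A into a four-carbon vinylketene and a two-carbon oxygenated alkyne. Ring A is a resorcinol in which the C8 prenyl lies between the oxygen-bearing C8a and C7, the second prenyl sits on C6, and C5 and C4a carry hydrogen. Heating 2-prenylcyclobut-2-enone, a masked prenyl(vinyl)ketene, with the prenyl-substituted triisopropylsiloxyalkyne forms C8a–C8, C6–C7 and C4a–C8a in one operation. It delivers the benzene ring with both prenyl groups in place, the C8a oxygen free and the C7 oxygen silylated. The free phenol then directs formylation to C4a, ring C is closed as a chromone, and rhodium-catalysed asymmetric addition of phenylboronic acid sets C2 as S.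

Key step: step 5

Remark on the chemistry: compounds 8, 15 and 20 are racemic and their stereocentres are erased later; in step 10 the (S)-configured ligand is assumed to deliver phenyl to the Re face of C2 by analogy with its sense on cyclic enones, and the ligand antipode is used if the first run shows the opposite sense.

**Route**

Step 1
Reactants: 1 ethoxyacetylene; 2 prenyl bromide (1-bromo-3-methylbut-2-ene)
Product: 4 1-ethoxy-5-methylhex-4-en-1-yne, via lithium ethoxyacetylide 3 (not isolated)
Conditions: n-BuLi, THF, −78 °C; then 2, DMPU, −78 °C → rt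
Reagents that add atoms: none
Why: Deprotonation of the terminal ynol ether and SN2 alkylation of the lithium acetylide at the primary carbon of the allylic bromide in a dipolar cosolvent (acetylide alkylation).

Step 2
Reactants: 4 1-ethoxy-5-methylhex-4-en-1-yne; 5 acetone
Product: 7 3-ethoxy-2-(3-methylbut-2-enyl)cyclobut-2-en-1-one, via ketene 6 (not isolated)
Conditions: acetone pyrolysis (ketene lamp, ca. 700 °C), ketene stream into 4, CH2Cl2, 0 °C → rt
Reagents that add atoms: none
Why: Thermal [2+2] cycloaddition of ketene to an alkoxyalkyne, in which the nucleophilic prenyl-bearing alkyne carbon bonds to the ketene carbonyl carbon, so that prenyl ends at C2 and ethoxy at C3 as the later transposition requires (a prenyl group carried by the ketene would instead end on the saturated C4).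

Step 3
Reactants: 7 3-ethoxy-2-(3-methylbut-2-enyl)cyclobut-2-en-1-one
Product: 9 2-(3-methylbut-2-enyl)cyclobut-2-en-1-one, via allylic cyclobutenol 8 (not isolated)
Conditions: i-Bu2AlH, CH2Cl2, −78 °C; then 1 M HCl, 0 °C; product kept as a toluene solution
Reagents that add atoms: water, O
Why: 1,2-Hydride reduction of the vinylogous ester and acid hydrolysis of the 3-ethoxy allylic alcohol with allylic transposition (Stork–Danheiser sequence) move the carbonyl to the former C3, which leaves prenyl on the α-carbon of the new enone and only hydrogen on C3 and C4.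

Step 4
Reactants: 10 ethyl 4-methylpent-3-enoate
Product: 13 triisopropyl(5-methylhex-4-en-1-ynyloxy)silane, via dibromo enolate 11 (not isolated), via lithium ynolate 12 (not isolated)
Conditions: CH2Br2, LiTMP, THF, −78 °C; then 10; n-BuLi, −78 °C → rt; TIPSCl, −78 °C → rt
Reagents that add atoms: dibromomethane, BrCBr; triisopropylsilyl chloride, CC(C)[Si](Cl)(C(C)C)C(C)C
Why: Kowalski ester homologation, in which LiCHBr2 adds to the ester, bromine–lithium exchange on the dibromo enolate triggers 1,2-shift of the prenyl group to give the ynolate, and the bulky silyl chloride traps it on oxygen.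

Step 5
Reactants: 9 2-(3-methylbut-2-enyl)cyclobut-2-en-1-one; 13 triisopropyl(5-methylhex-4-en-1-ynyloxy)silane
Product: 18 2,4-bis(3-methylbut-2-enyl)-3-(triisopropylsilyloxy)phenol, via vinylketene 14 (not isolated), via 4-vinylcyclobutenone 15 (not isolated), via dienylketene 16 (not isolated), via cyclohexadienone 17 (not isolated)
Conditions: toluene, 80 °C, then 110 °C
Reagents that add atoms: none
Why: Four-electron electrocyclic opening of cyclobutenone 9 gives vinylketene 14, which adds the siloxyalkyne in a [2+2] cycloaddition to 4-vinylcyclobutenone 15; this opens again to dienylketene 16, which closes and tautomerises through 17 to the phenol. The closest known reaction type is the Danheiser benzannulation of cyclobutenones with siloxyalkynes, which gives resorcinol monosilyl ethers. Ring A is closed by a thermal disrotatory six-electron electrocyclisation joining the ketene carbon (C8a) to the vinyl terminus (C4a), after the cycloaddition has made C8a–C8 and C6–C7. No stereocentre is created, because the quaternary carbon of 15 becomes trigonal on ring opening. The step needs regioselectivity in the ketene–alkyne union, and the polarised ynol silyl ether secures it: its nucleophilic prenyl-bearing carbon attacks the ketene carbonyl carbon, so that this prenyl ends between the two oxygens and the silyloxy carbon joins the prenyl-bearing ketene carbon. Chemoselectivity follows from the ketene reacting far faster at the electron-rich alkyne than at the isolated trisubstituted alkenes, and the triisopropylsilyl group stays on the oxygen that becomes the C7 oxygen.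

Step 6
Reactants: 18 2,4-bis(3-methylbut-2-enyl)-3-(triisopropylsilyloxy)phenol
Product: 19 2-hydroxy-3,5-bis(3-methylbut-2-enyl)-4-(triisopropylsilyloxy)benzaldehyde
Conditions: MgCl2, Et3N, (CH2O)n, THF, reflux
Reagents that add atoms: paraformaldehyde (formaldehyde unit), C=O
Why: Magnesium-phenoxide-directed ortho-formylation (Casnati–Skattebøl reaction) is specific for the position next to the free hydroxyl, here the only open one (C4a), and avoids the acids and electrophiles that would attack the prenyl groups.

Step 7
Reactants: 19 2-hydroxy-3,5-bis(3-methylbut-2-enyl)-4-(triisopropylsilyloxy)benzaldehyde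
Product: 20 6-(1-hydroxyethyl)-2,4-bis(3-methylbut-2-enyl)-3-(triisopropylsilyloxy)phenol (racemic)
Conditions: MeMgBr (3 equiv), THF, 0 °C → rt; aq NH4Cl
Reagents that add atoms: methylmagnesium bromide, C[Mg]Br
Why: Grignard addition to the aldehyde after deprotonation of the phenol, giving a racemic carbinol whose stereocentre is removed in the next step.

Step 8
Reactants: 20 6-(1-hydroxyethyl)-2,4-bis(3-methylbut-2-enyl)-3-(triisopropylsilyloxy)phenol
Product: 21 1-[2-hydroxy-3,5-bis(3-methylbut-2-enyl)-4-(triisopropylsilyloxy)phenyl]ethan-1-one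
Conditions: activated MnO2, CH2Cl2, rt
Reagents that add atoms: none
Why: Manganese dioxide oxidises the benzylic alcohol selectively and should leave the trisubstituted alkenes and the aryl silyl ether untouched, the product being stabilised by its internal hydrogen bond.

Step 9
Reactants: 21 1-[2-hydroxy-3,5-bis(3-methylbut-2-enyl)-4-(triisopropylsilyloxy)phenyl]ethan-1-one
Product: 23 6,8-bis(3-methylbut-2-enyl)-7-(triisopropylsilyloxy)-4H-chromen-4-one, via enaminone 22 (not isolated)
Conditions: Me2NCH(OMe)2, toluene, 90 °C; then 1 M HCl, CH2Cl2, rt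
Reagents that add atoms: N,N-dimethylformamide dimethyl acetal, CN(C)C(OC)OC
Why: Condensation of the methyl ketone with the formamide acetal and acid-promoted 6-endo addition–elimination of the phenol close ring C as the chromone (enaminone route to chromones), the acetal supplying C2.

Step 10
Reactants: 23 6,8-bis(3-methylbut-2-enyl)-7-(triisopropylsilyloxy)-4H-chromen-4-one; 24 phenylboronic acid
Product: 25 (2S)-6,8-bis(3-methylbut-2-enyl)-2-phenyl-7-(triisopropylsilyloxy)-2,3-dihydro-4H-chromen-4-one
Conditions: PhB(OH)2, [RhOH((S)-MeO-F12-BIPHEP)]2 (cat.), CH2Cl2/H2O, 30 °C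
Reagents that add atoms: none
Why: Rhodium-catalysed asymmetric 1,4-addition of an arylboronic acid to a chromone (Hayashi–Miyaura reaction with an electron-poor atropisomeric bisphosphine), in which the chiral ligand directs phenyl to the Re face of C2 to set 2S and the base-free, mild medium avoids retro-oxa-Michael opening.

Step 11
Reactants: 25 (2S)-6,8-bis(3-methylbut-2-enyl)-2-phenyl-7-(triisopropylsilyloxy)-2,3-dihydro-4H-chromen-4-one
Product: 26 (2S)-7-hydroxy-6,8-bis(3-methylbut-2-enyl)-2-phenyl-2,3-dihydro-4H-chromen-4-one (7-hydroxy-6,8-diprenylflavanone)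
Conditions: TBAF, AcOH (1:1), THF, 0 °C
Reagents that add atoms: none
Why: Fluoride cleavage of the aryl silyl ether, buffered with acetic acid so that no enolate forms and the C2 stereocentre is not scrambled by ring opening.

**Compound list**

1 | ethoxyacetylene | C#COCC | starting material
2 | prenyl bromide (1-bromo-3-methylbut-2-ene) | CC(C)=CCBr | starting material
3 | lithium ethoxyacetylide (not isolated) | [Li]C#COCC | intermediate
4 | 1-ethoxy-5-methylhex-4-en-1-yne | CCOC#CCC=C(C)C | intermediate
5 | acetone | CC(C)=O | starting material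
6 | ketene (not isolated) | C=C=O | intermediate
7 | 3-ethoxy-2-(3-methylbut-2-enyl)cyclobut-2-en-1-one | CCOC1=C(CC=C(C)C)C(=O)C1 | intermediate
8 | 3-ethoxy-2-(3-methylbut-2-enyl)cyclobut-2-en-1-ol, racemic (not isolated) | CCOC1=C(CC=C(C)C)C(O)C1 | intermediate
9 | 2-(3-methylbut-2-enyl)cyclobut-2-en-1-one | O=C1CC=C1CC=C(C)C | intermediate
10 | ethyl 4-methylpent-3-enoate | CCOC(=O)CC=C(C)C | starting material
11 | lithium 1,1-dibromo-5-methylhexa-1,4-dien-2-olate (not isolated) | [Li]OC(CC=C(C)C)=C(Br)Br | intermediate
12 | lithium 5-methylhex-4-en-1-yn-1-olate (not isolated) | [Li]OC#CCC=C(C)C | intermediate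
13 | triisopropyl(5-methylhex-4-en-1-ynyloxy)silane | CC(C)=CCC#CO[Si](C(C)C)(C(C)C)C(C)C | intermediate
14 | 2-ethenyl-5-methylhexa-1,4-dien-1-one, the prenyl(vinyl)ketene (not isolated) | C=CC(CC=C(C)C)=C=O | intermediate
15 | 4-ethenyl-2,4-bis(3-methylbut-2-enyl)-3-(triisopropylsilyloxy)cyclobut-2-en-1-one, racemic (not isolated) | C=CC1(CC=C(C)C)C(=O)C(CC=C(C)C)=C1O[Si](C(C)C)(C(C)C)C(C)C | intermediate
16 | (3E)-2,4-bis(3-methylbut-2-enyl)-3-(triisopropylsilyloxy)hexa-1,3,5-trien-1-one, ketene carbon and vinyl group cis (not isolated) | O=C=C(CC=C(C)C)/C(O[Si](C(C)C)(C(C)C)C(C)C)=C(\C=C)CC=C(C)C | intermediate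
17 | 2,4-bis(3-methylbut-2-enyl)-3-(triisopropylsilyloxy)cyclohexa-2,4-dien-1-one (not isolated) | O=C1CC=C(CC=C(C)C)C(O[Si](C(C)C)(C(C)C)C(C)C)=C1CC=C(C)C | intermediate
18 | 2,4-bis(3-methylbut-2-enyl)-3-(triisopropylsilyloxy)phenol | CC(C)=CCc1ccc(O)c(CC=C(C)C)c1O[Si](C(C)C)(C(C)C)C(C)C | intermediate
19 | 2-hydroxy-3,5-bis(3-methylbut-2-enyl)-4-(triisopropylsilyloxy)benzaldehyde | O=Cc1cc(CC=C(C)C)c(O[Si](C(C)C)(C(C)C)C(C)C)c(CC=C(C)C)c1O | intermediate
20 | 6-(1-hydroxyethyl)-2,4-bis(3-methylbut-2-enyl)-3-(triisopropylsilyloxy)phenol, racemic | CC(O)c1cc(CC=C(C)C)c(O[Si](C(C)C)(C(C)C)C(C)C)c(CC=C(C)C)c1O | intermediate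
21 | 1-[2-hydroxy-3,5-bis(3-methylbut-2-enyl)-4-(triisopropylsilyloxy)phenyl]ethan-1-one | CC(=O)c1cc(CC=C(C)C)c(O[Si](C(C)C)(C(C)C)C(C)C)c(CC=C(C)C)c1O | intermediate
22 | (E)-3-(dimethylamino)-1-[2-hydroxy-3,5-bis(3-methylbut-2-enyl)-4-(triisopropylsilyloxy)phenyl]prop-2-en-1-one (not isolated) | CN(C)/C=C/C(=O)c1cc(CC=C(C)C)c(O[Si](C(C)C)(C(C)C)C(C)C)c(CC=C(C)C)c1O | intermediate
23 | 6,8-bis(3-methylbut-2-enyl)-7-(triisopropylsilyloxy)-4H-chromen-4-one | O=c1ccoc2c(CC=C(C)C)c(O[Si](C(C)C)(C(C)C)C(C)C)c(CC=C(C)C)cc12 | intermediate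
24 | phenylboronic acid | OB(O)c1ccccc1 | starting material
25 | (2S)-6,8-bis(3-methylbut-2-enyl)-2-phenyl-7-(triisopropylsilyloxy)-2,3-dihydro-4H-chromen-4-one | CC(C)=CCc1cc2c(c(CC=C(C)C)c1O[Si](C(C)C)(C(C)C)C(C)C)O[C@H](c1ccccc1)CC2=O | intermediate
26 | (2S)-7-hydroxy-6,8-bis(3-methylbut-2-enyl)-2-phenyl-2,3-dihydro-4H-chromen-4-one | CC(C)=CCc1cc2c(c(CC=C(C)C)c1O)O[C@H](c1ccccc1)CC2=O | target

**Step count.** Total: 11 steps. Longest linear sequence: 10 steps (steps 1, 2, 3, 5, 6, 7, 8, 9, 10, 11); step 4 is the one-step side branch.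

**Steps most likely to fail**

Step 5. The strained cyclobutenone, unsubstituted at its β-carbon, may be lost by oligomerisation or conjugate addition before it opens at 80 °C, so that the vinylketene never meets the alkyne. The fallback generates the same vinylketene 14 at room temperature by photochemical Wolff rearrangement, the diazo ketone variant of this benzannulation. It sets out from siloxyalkyne 13 and comes back to the route at phenol 18. Commercial 5-methylhex-4-enoic acid is converted with carbonyldiimidazole and N,O-dimethylhydroxylamine hydrochloride into N-methoxy-N,5-dimethylhex-4-enamide F1. Vinylmagnesium bromide (THF, 0 °C, cold acidic quench) then gives 7-methylocta-1,6-dien-3-one F2. Detrifluoroacetylative diazo transfer follows: LiHMDS and 2,2,2-trifluoroethyl trifluoroacetate at −78 °C give 1,1,1-trifluoro-3-(3-methylbut-2-enyl)hex-5-ene-2,4-dione F3, and methanesulfonyl azide, Et3N and water in MeCN give 4-diazo-7-methylocta-1,6-dien-3-one F4. Irradiation of F4 with 13 in 1,2-dichloroethane (medium-pressure mercury lamp, Pyrex, rt), followed by warming to 80 °C, should lead through 14, 15, 16 and 17 to 18.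

Step 4. Deprotonation of the β,γ-unsaturated ester at its doubly activated α-position may compete with carbonyl addition of the carbenoid, so that enolisation and double-bond migration replace homologation. The fallback reaches the ynolate by oxidation of an acetylide instead. It sets out from prenyl bromide 2 and comes back to the route at lithium ynolate 12, and so at 13. Coupling of 2 with ethynylmagnesium bromide (CuCl cat., THF) gives 5-methylhex-4-en-1-yne F5. n-BuLi (THF, −78 °C) gives lithium 5-methylhex-4-en-1-yn-1-ide F6. Oxygen transfer from lithium tert-butyl peroxide (t-BuOOH, LiHMDS, −78 → 0 °C) gives 12, which is silylated on oxygen with TIPSOTf at −78 °C to 13.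

Step 10. Insertion into the electron-rich chromone flanked by the C8 prenyl group may be slow or poorly face-selective, and the product may open to the chalcone under the aqueous conditions. The fallback builds ring C from a chalcone and resolves the racemate. It sets out from ketone 21 and comes back to the route at 25. Condensation of 21 with benzaldehyde (pyrrolidine, EtOH, 50 °C) gives (E)-1-[2-hydroxy-3,5-bis(3-methylbut-2-enyl)-4-(triisopropylsilyloxy)phenyl]-3-phenylprop-2-en-1-one F7. Oxa-Michael closure (NaOAc, EtOH, reflux) gives racemic 6,8-bis(3-methylbut-2-enyl)-2-phenyl-7-(triisopropylsilyloxy)-2,3-dihydro-4H-chromen-4-one F8. Kinetic resolution by asymmetric transfer hydrogenation (RuCl(p-cymene)(TsDPEN), HCO2H/Et3N, catalyst antipode chosen to reduce the 2R ketone) should leave 25 unreduced. The 2R enantiomer is converted into (2R,4R)-6,8-bis(3-methylbut-2-enyl)-2-phenyl-7-(triisopropylsilyloxy)-3,4-dihydro-2H-chromen-4-ol F9, which is separated by chromatography.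

Further compounds
F1 | step 5 | N-methoxy-N,5-dimethylhex-4-enamide | CON(C)C(=O)CCC=C(C)C
F2 | step 5 | 7-methylocta-1,6-dien-3-one | C=CC(=O)CCC=C(C)C
F3 | step 5 | 1,1,1-trifluoro-3-(3-methylbut-2-enyl)hex-5-ene-2,4-dione | C=CC(=O)C(CC=C(C)C)C(=O)C(F)(F)F
F4 | step 5 | 4-diazo-7-methylocta-1,6-dien-3-one | C=CC(=O)C(=[N+]=[N-])CC=C(C)C
F5 | step 4 | 5-methylhex-4-en-1-yne | C#CCC=C(C)C
F6 | step 4 | lithium 5-methylhex-4-en-1-yn-1-ide | [Li]C#CCC=C(C)C
F7 | step 10 | (E)-1-[2-hydroxy-3,5-bis(3-methylbut-2-enyl)-4-(triisopropylsilyloxy)phenyl]-3-phenylprop-2-en-1-one | O=C(/C=C/c1ccccc1)c1cc(CC=C(C)C)c(O[Si](C(C)C)(C(C)C)C(C)C)c(CC=C(C)C)c1O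
F8 | step 10 | racemic 6,8-bis(3-methylbut-2-enyl)-2-phenyl-7-(triisopropylsilyloxy)-2,3-dihydro-4H-chromen-4-one | CC(C)=CCc1cc2c(c(CC=C(C)C)c1O[Si](C(C)C)(C(C)C)C(C)C)OC(c1ccccc1)CC2=O
F9 | step 10 | (2R,4R)-6,8-bis(3-methylbut-2-enyl)-2-phenyl-7-(triisopropylsilyloxy)-3,4-dihydro-2H-chromen-4-ol | CC(C)=CCc1cc2c(c(CC=C(C)C)c1O[Si](C(C)C)(C(C)C)C(C)C)O[C@@H](c1ccccc1)C[C@H]2O
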